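**Retrosynthetic overview**

1. Target 16 ⇐ triether 15 (BBr3) ⇐ pentabromo ketone 13 (NaBH4, then Et3SiH/CF3CO2H) ⇐ ketone 12 (threefold bromination of ring B).
2. Feature relied on: ring B carries the benzylic carbon at C1, Br at C2, OH at C3 and C4, and Br at C5 and C6, so the carbon substituent is para to the C4 oxygen and meta to the C3 oxygen. A 3-methoxyfuran delivers this pattern when its C2 (which keeps the ring oxygen, later the C3 hydroxyl) bonds to the terminal carbon of an aryl ethynyl ketone and its methoxy carbon becomes C4.
3. Key disconnection: ring B of 12 ⇒ 3-methoxyfuran 10 + ynone 8, by [4+2] cycloaddition (new bonds C2–C3 and C1–C6 of ring B) and acid opening of the oxygen bridge.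
4. Ynone 8 ⇐ veratrole (ring A) by double ortho-lithiation/bromination, lithiation/formylation, ethynyl Grignard addition and MnO2 oxidation; 10 ⇐ 3-bromofuran.
5. Ring order: ring A is purchased and ring B is the only ring constructed (key step). The carbonyl is kept until ring B is fully brominated because it deactivates the single free C–H of ring A.

Key step: step 6

Remark: the target is achiral. The stereocentres of 7, 11 and 14 are racemic and are removed in the operation that follows. Ring atoms are numbered from the carbon that carries the bridging carbon (C1).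

**Route**

Step 1
Reactants: 1 veratrole
Product: 3 1,4-dibromo-2,3-dimethoxybenzene, via dilithioveratrole 2 (not isolated)
Conditions: n-BuLi (3 equiv), TMEDA (3 equiv), Et2O, 0 → 35 °C; then BrCCl2CCl2Br (3 equiv), THF, −78 → 23 °C
Reagents that add atoms: 1,2-dibromo-1,1,2,2-tetrachloroethane, BrC(Cl)(Cl)C(Cl)(Cl)Br
Why: Double directed ortho-metalation, in which each methoxy group steers n-BuLi/TMEDA to its free ortho position, followed by bromination of the dilithio species through halogen–metal exchange; direct electrophilic bromination would give the unwanted 4,5-isomer.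

Step 2
Reactants: 3 1,4-dibromo-2,3-dimethoxybenzene
Product: 5 2,5-dibromo-3,4-dimethoxybenzaldehyde, via aryllithium 4 (not isolated)
Conditions: LDA (1.1 equiv), THF, −78 °C; then DMF, −78 → 0 °C; 1 M HCl
Reagents that add atoms: N,N-dimethylformamide, CN(C)C=O
Why: Deprotonative lithiation next to bromine followed by formylation with DMF, the sequence that turns 1,4-dibromobenzene into 2,5-dibromobenzaldehyde; the two ring hydrogens of 3 are equivalent, so only one aldehyde can form, and −78 °C should suppress aryne formation and halogen migration.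

Step 3
Reactants: 5 2,5-dibromo-3,4-dimethoxybenzaldehyde; 6 ethynylmagnesium bromide
Product: 7 rac-1-(2,5-dibromo-3,4-dimethoxyphenyl)prop-2-yn-1-ol
Conditions: THF, 0 °C; aq NH4Cl
Reagents that add atoms: none
Why: Grignard 1,2-addition of an alkynylmagnesium halide to an aromatic aldehyde; the reagent does not exchange with aryl bromides, and the new carbinol centre is racemic and is removed in step 4.

Step 4
Reactants: 7 rac-1-(2,5-dibromo-3,4-dimethoxyphenyl)prop-2-yn-1-ol
Product: 8 1-(2,5-dibromo-3,4-dimethoxyphenyl)prop-2-yn-1-one
Conditions: MnO2 (activated, excess), CH2Cl2, 23 °C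
Reagents that add atoms: none
Why: MnO2 oxidation of a benzylic, propargylic alcohol under neutral conditions, which should leave the nucleophile-sensitive terminal ynone intact.

Step 5
Reactants: 9 3-bromofuran
Product: 10 3-methoxyfuran
Conditions: NaOMe (3 equiv), CuBr (10 mol %), MeOH, 90 °C, sealed tube; distillation
Reagents that add atoms: sodium methoxide, [Na+].[O-]C
Why: CuBr-catalysed Ullmann-type methoxylation of a 3-haloheteroarene, as used to make 3-methoxythiophene from 3-bromothiophene; the volatile, acid-sensitive product is distilled and used at once.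

Step 6
Reactants: 8 1-(2,5-dibromo-3,4-dimethoxyphenyl)prop-2-yn-1-one; 10 3-methoxyfuran
Product: 12 (2,5-dibromo-3,4-dimethoxyphenyl)(3-hydroxy-4-methoxyphenyl)methanone, via oxanorbornadiene adduct 11 (not isolated)
Conditions: CH2Cl2, 0 → 23 °C, dark, diene in excess (2.5 equiv); then CF3CO2H (cat.), 0 → 23 °C
Reagents that add atoms: none
Why: Diene 10 is electron-rich with its largest HOMO coefficient at C2 (next to the methoxy carbon), and ynone 8 has its largest LUMO coefficient at the terminal alkyne carbon, so a normal-demand, asynchronous Diels–Alder reaction should join furan C2 to the terminal alkyne carbon and furan C5 to the acyl-bearing carbon to give oxanorbornadiene 11. Acid then ionises the bridge C–O bond at the former furan C5, since only that allyl cation terminates on the methoxy-bearing carbon as an oxocarbenium ion, and loss of the proton from the former furan C2 aromatises the ring with the bridge oxygen retained there as the phenol. The nearest established reaction class is the cycloaddition of 2- and 3-alkoxyfurans to acetylenic esters and ketones, whose oxygen-bridged adducts isomerise to phenols on contact with acid. Ring B is closed by an intermolecular [4+2] cycloaddition that makes both new ring bonds (C2–C3 and C1–C6), its six atoms being the four furan carbons and the two alkyne carbons. The two bridgehead stereocentres of 11 form as a racemate, are tied to each other by the bridge and vanish on aromatisation, so no stereocontrol is required. Regioselectivity is needed twice, in the cycloaddition and in the bridge opening, and the 3-methoxy group secures both; the overall change is an addition followed by an isomerisation, so all atoms of 8 and 10 are retained in 12.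

Step 7
Reactants: 12 (2,5-dibromo-3,4-dimethoxyphenyl)(3-hydroxy-4-methoxyphenyl)methanone
Product: 13 (2,5-dibromo-3,4-dimethoxyphenyl)(2,3,6-tribromo-5-hydroxy-4-methoxyphenyl)methanone
Conditions: Br2 (4 equiv), Fe powder (cat.), AcOH, 23 → 60 °C; aq NaHSO3
Reagents that add atoms: bromine, BrBr
Why: Electrophilic aromatic bromination, in which the phenol directs bromine to C2 and C6 of ring B and the methoxy group to C5, while ring A should stay untouched because its only free position is ortho to the carbonyl on a ring that already carries two bromines and whose para methoxy group is twisted out of conjugation by its two neighbours.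

Step 8
Reactants: 13 (2,5-dibromo-3,4-dimethoxyphenyl)(2,3,6-tribromo-5-hydroxy-4-methoxyphenyl)methanone
Product: 14 rac-(2,5-dibromo-3,4-dimethoxyphenyl)(2,3,6-tribromo-5-hydroxy-4-methoxyphenyl)methanol
Conditions: NaBH4 (excess), THF/MeOH, 0 → 40 °C; then H2O
Reagents that add atoms: none
Why: Borohydride reduction of a diaryl ketone; aryl bromides are inert to NaBH4 and the electron-poor carbonyl should accept the small hydride despite three ortho bromines, the carbinol centre being racemic and removed in step 9.

Step 9
Reactants: 14 rac-(2,5-dibromo-3,4-dimethoxyphenyl)(2,3,6-tribromo-5-hydroxy-4-methoxyphenyl)methanol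
Product: 15 2,4,5-tribromo-3-[(2,5-dibromo-3,4-dimethoxyphenyl)methyl]-6-methoxyphenol
Conditions: Et3SiH (4 equiv), CF3CO2H/CH2Cl2, 0 → 40 °C; aq NaHCO3
Reagents that add atoms: none
Why: Ionic hydrogenation, in which CF3CO2H ionises the benzhydrol to a diarylmethyl cation supported by the para methoxy groups and Et3SiH delivers hydride; C–Br bonds and methyl ethers are not affected.

Step 10
Reactants: 15 2,4,5-tribromo-3-[(2,5-dibromo-3,4-dimethoxyphenyl)methyl]-6-methoxyphenol
Product: 16 3,4,6-tribromo-5-[(2,5-dibromo-3,4-dihydroxyphenyl)methyl]benzene-1,2-diol (CNP0260137.0)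
Conditions: BBr3 (6 equiv), CH2Cl2, −78 → 23 °C, argon; then ice water
Reagents that add atoms: none
Why: BBr3 cleavage of aryl methyl ethers (boron–oxygen complexation, then bromide attack on the methyl group), a standard way to free brominated catechols without touching C–Br bonds or the diarylmethane.

**Compound list**

1 | veratrole (1,2-dimethoxybenzene) | COc1ccccc1OC | starting material
2 | 3,6-dilithioveratrole (1,4-dilithio-2,3-dimethoxybenzene) | [Li]c1ccc([Li])c(OC)c1OC | intermediate
3 | 1,4-dibromo-2,3-dimethoxybenzene | COc1c(Br)ccc(Br)c1OC | intermediate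
4 | (2,5-dibromo-3,4-dimethoxyphenyl)lithium | [Li]c1cc(Br)c(OC)c(OC)c1Br | intermediate
5 | 2,5-dibromo-3,4-dimethoxybenzaldehyde | O=Cc1cc(Br)c(OC)c(OC)c1Br | intermediate
6 | ethynylmagnesium bromide | C#C[Mg]Br | starting material
7 | rac-1-(2,5-dibromo-3,4-dimethoxyphenyl)prop-2-yn-1-ol | C#CC(O)c1cc(Br)c(OC)c(OC)c1Br | intermediate
8 | 1-(2,5-dibromo-3,4-dimethoxyphenyl)prop-2-yn-1-one | C#CC(=O)c1cc(Br)c(OC)c(OC)c1Br | intermediate
9 | 3-bromofuran | Brc1ccoc1 | starting material
10 | 3-methoxyfuran | COc1ccoc1 | intermediate
11 | rac-(2,5-dibromo-3,4-dimethoxyphenyl)(5-methoxy-7-oxabicyclo[2.2.1]hepta-2,5-dien-2-yl)methanone (relative configuration fixed by the bridge) | COC1=CC2OC1C=C2C(=O)c1cc(Br)c(OC)c(OC)c1Br | intermediate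
12 | (2,5-dibromo-3,4-dimethoxyphenyl)(3-hydroxy-4-methoxyphenyl)methanone | COc1ccc(C(=O)c2cc(Br)c(OC)c(OC)c2Br)cc1O | intermediate
13 | (2,5-dibromo-3,4-dimethoxyphenyl)(2,3,6-tribromo-5-hydroxy-4-methoxyphenyl)methanone | COc1c(O)c(Br)c(C(=O)c2cc(Br)c(OC)c(OC)c2Br)c(Br)c1Br | intermediate
14 | rac-(2,5-dibromo-3,4-dimethoxyphenyl)(2,3,6-tribromo-5-hydroxy-4-methoxyphenyl)methanol | COc1c(O)c(Br)c(C(O)c2cc(Br)c(OC)c(OC)c2Br)c(Br)c1Br | intermediate
15 | 2,4,5-tribromo-3-[(2,5-dibromo-3,4-dimethoxyphenyl)methyl]-6-methoxyphenol | COc1c(O)c(Br)c(Cc2cc(Br)c(OC)c(OC)c2Br)c(Br)c1Br | intermediate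
16 | 3,4,6-tribromo-5-[(2,5-dibromo-3,4-dihydroxyphenyl)methyl]benzene-1,2-diol | Oc1c(Br)cc(Cc2c(Br)c(O)c(O)c(Br)c2Br)c(Br)c1O | target

**Step count and risks**

Total steps: 10. Longest linear sequence: 9 (steps 1–4 and 6–10); step 5 is a one-step side branch.

Steps most likely to fail:

Step 6. The furan may add to the ynone as a carbon nucleophile (conjugate addition at C2 without ring closure), the acid-sensitive diene may oligomerise before it cycloadds, or the bridge may open in the other sense. The fallback gives up the cycloaddition and joins the two rings by carbonyl addition. It sets out from aldehyde 5 and returns at 12. Purchased 5-bromo-2-methoxyphenol is protected with MOMCl and i-Pr2NEt in CH2Cl2 to give 4-bromo-1-methoxy-2-(methoxymethoxy)benzene F1. Magnesium turnings in THF convert it into [4-methoxy-3-(methoxymethoxy)phenyl]magnesium bromide F2. Addition of this reagent to 5 at 0 °C (aq NH4Cl quench) should give rac-(2,5-dibromo-3,4-dimethoxyphenyl)[4-methoxy-3-(methoxymethoxy)phenyl]methanol F3. MnO2 in CH2Cl2 oxidises it to (2,5-dibromo-3,4-dimethoxyphenyl)[4-methoxy-3-(methoxymethoxy)phenyl]methanone F4, and HCl in MeOH removes the acetal to give 12.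

Step 7. The third bromination (C5 of ring B) may stall once the ring carries two bromines and the acyl group, and forcing it may start substitution at C6 of ring A or ether cleavage by the HBr formed. The fallback brings the C5 bromine in with the diene. It sets out from ynone 8 and returns at 13. Purchased 3,4-dibromofuran is mono-methoxylated (NaOMe, CuBr, MeOH, 90 °C) to 3-bromo-4-methoxyfuran F5. Cycloaddition of F5 with 8 in toluene at 23–60 °C should give rac-(6-bromo-5-methoxy-7-oxabicyclo[2.2.1]hepta-2,5-dien-2-yl)(2,5-dibromo-3,4-dimethoxyphenyl)methanone F6, with the methoxy group again directing the regiochemistry. Catalytic CF3CO2H opens it to (3-bromo-5-hydroxy-4-methoxyphenyl)(2,5-dibromo-3,4-dimethoxyphenyl)methanone F7. Br2 (2 equiv) in AcOH at 23 °C then only has to fill the two positions ortho and para to the phenol, which gives 13.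

Step 9. Ionisation of the benzhydrol may be too slow, because the cation carries five bromines and both rings are twisted by ortho bromines; the alcohol may then be trapped as its trifluoroacetate or dimerise to an ether instead of being reduced. The fallback reduces before brominating. It sets out from 12 and returns at 15. NaBH4 in MeOH reduces 12 to rac-(2,5-dibromo-3,4-dimethoxyphenyl)(3-hydroxy-4-methoxyphenyl)methanol F8. Et3SiH in CF3CO2H/CH2Cl2 at 0 °C converts it to 5-[(2,5-dibromo-3,4-dimethoxyphenyl)methyl]-2-methoxyphenol F9, the cation now being stabilised by an unhindered para-methoxyphenyl ring. Br2 (3 equiv) in AcOH at 0–23 °C then brominates the three free positions of the phenol ring, which remain far more activated than C6 of ring A, to give 15.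

**Further compounds**

F1 | step 6 | 4-bromo-1-methoxy-2-(methoxymethoxy)benzene | COCOc1cc(Br)ccc1OC
F2 | step 6 | [4-methoxy-3-(methoxymethoxy)phenyl]magnesium bromide | COCOc1cc([Mg]Br)ccc1OC
F3 | step 6 | rac-(2,5-dibromo-3,4-dimethoxyphenyl)[4-methoxy-3-(methoxymethoxy)phenyl]methanol | COCOc1cc(C(O)c2cc(Br)c(OC)c(OC)c2Br)ccc1OC
F4 | step 6 | (2,5-dibromo-3,4-dimethoxyphenyl)[4-methoxy-3-(methoxymethoxy)phenyl]methanone | COCOc1cc(C(=O)c2cc(Br)c(OC)c(OC)c2Br)ccc1OC
F5 | step 7 | 3-bromo-4-methoxyfuran | COc1cocc1Br
F6 | step 7 | rac-(6-bromo-5-methoxy-7-oxabicyclo[2.2.1]hepta-2,5-dien-2-yl)(2,5-dibromo-3,4-dimethoxyphenyl)methanone | COC1=C(Br)C2OC1C=C2C(=O)c1cc(Br)c(OC)c(OC)c1Br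
F7 | step 7 | (3-bromo-5-hydroxy-4-methoxyphenyl)(2,5-dibromo-3,4-dimethoxyphenyl)methanone | COc1c(O)cc(C(=O)c2cc(Br)c(OC)c(OC)c2Br)cc1Br
F8 | step 9 | rac-(2,5-dibromo-3,4-dimethoxyphenyl)(3-hydroxy-4-methoxyphenyl)methanol | COc1ccc(C(O)c2cc(Br)c(OC)c(OC)c2Br)cc1O
F9 | step 9 | 5-[(2,5-dibromo-3,4-dimethoxyphenyl)methyl]-2-methoxyphenol | COc1ccc(Cc2cc(Br)c(OC)c(OC)c2Br)cc1O
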